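**Plan**

- Numbering: C1 is the free carboxyl, C3 the carbinol carbon, C5 the carboxyl esterified by (Z)-sinapyl alcohol. Cuts, in order: the C5 acyl–O bond to the sinapyl alcohol; the C3–O bond (traced back to C3–B); the C2=C3 bond of an (E)-β-methyl enoate (Horner–Wadsworth–Emmons); the side-chain C=C bond of the alcohol (Still–Gennari olefination of syringaldehyde).
- Enabling feature: C3 is a quaternary carbinol carbon carrying CH3 and OH and lying β to the C1 carbonyl, i.e. the formal hydrate of a β-methyl enoate. The only ring is the purchased benzene ring, so no ring is formed.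
- Forward order of the chain: phosphonate ester, E-enoate, copper–boryl conjugate addition (C3–B), C–B to C–O oxidation, C5 acetal to acid, esterification with the silylated Z-alcohol, one fluoride step for phenol and C1 acid.
- C5 is carried as a dimethyl acetal (aldehyde level) rather than as a protected primary alcohol, because a free 5-hydroxy ester would be a mevalonate ester and would close to mevalonolactone with loss of the C1 ester.
- Stereochemistry: C3 (R in the target) comes from the chiral ligand on copper in the boryl addition and is carried through the oxidation with retention; the Z-alkene comes from the Still–Gennari olefination.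

Key step: step 3

Remark: which antipode of the bisphosphine sends boron to the C3 Si face is fixed by a trial run before scale-up (both antipodes are sold); (S,S)-2,3-bis(tert-butylmethylphosphino)quinoxaline, (S,S)-QuinoxP*, is written below as the working choice.

**Route**

Step 1
Reactants: 1 diethylphosphonoacetic acid; 2 2-(trimethylsilyl)ethanol
Product: 3 2-(trimethylsilyl)ethyl 2-(diethoxyphosphoryl)acetate
Conditions: DCC (1.1 equiv), DMAP (0.1 equiv), CH2Cl2, 0 °C to rt
Reagents that add atoms: none
Why: Steglich esterification of an unhindered acid with a primary alcohol through the O-acylisourea and the acylpyridinium should be clean, and neither partner carries a group sensitive to it.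

Step 2
Reactants: 3 2-(trimethylsilyl)ethyl 2-(diethoxyphosphoryl)acetate; 4 4,4-dimethoxybutan-2-one
Product: 5 2-(trimethylsilyl)ethyl (2E)-5,5-dimethoxy-3-methylpent-2-enoate
Conditions: NaH (1.0 equiv), 3 (1.05 equiv), THF, 0 °C; then 4 (1.2 equiv), 0 °C to rt; chromatography removes the Z isomer
Reagents that add atoms: none
Why: Horner–Wadsworth–Emmons olefination of a methyl ketone with a stabilised phosphonate anion should favour the E-enoate (ester cis to the small CH3), the preformed anion with a slight deficit of base avoids β-elimination of methoxide from the ketone, and the minor Z isomer should be separable on silica.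

Step 3
Reactants: 5 2-(trimethylsilyl)ethyl (2E)-5,5-dimethoxy-3-methylpent-2-enoate; 6 bis(pinacolato)diboron
Product: 7 2-(trimethylsilyl)ethyl (3R)-5,5-dimethoxy-3-methyl-3-(4,4,5,5-tetramethyl-1,3,2-dioxaborolan-2-yl)pentanoate
Conditions: 6 (1.2 equiv), CuCl (5 mol%), NaOtBu (7.5 mol%), (S,S)-QuinoxP* (6 mol%), MeOH (2 equiv), THF, rt; short silica plug
Reagents that add atoms: none
Why: CuCl, NaOtBu and the bisphosphine give L*Cu–OtBu, which undergoes σ-bond metathesis with 6 to L*Cu–Bpin; this monovalent copper–boryl adds syn across C2=C3 of 5 with boron on the β-carbon C3, and methanol protonates the copper enolate to release 7 and L*Cu–OMe, which re-enters the cycle with 6. The closest known reaction type is the monovalent-copper-catalysed enantioselective β-borylation of β,β-disubstituted α,β-unsaturated esters to tertiary boronates. No ring is closed; one C–B bond and one stereocentre are formed. C3 is set by the chiral ligand on copper, which should shield one enantioface so that boron enters on the C3 Si face of the E-enoate and gives the (R)-boronate. The step needs β-regioselectivity and enantiofacial selectivity: the first follows from the polarity of the enoate and the nucleophilic boryl ligand, the second from the geometrically pure E-alkene, whose β-substituents (CH3 against the branched CH2CH(OMe)2 arm) differ clearly in size. The acetal and the silylethyl ester should be inert to the nearly neutral catalytic conditions.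

Step 4
Reactants: 7 2-(trimethylsilyl)ethyl (3R)-5,5-dimethoxy-3-methyl-3-(4,4,5,5-tetramethyl-1,3,2-dioxaborolan-2-yl)pentanoate
Product: 9 2-(trimethylsilyl)ethyl (3S)-3-hydroxy-5,5-dimethoxy-3-methylpentanoate, via borate ester 8 (not isolated)
Conditions: NaBO3·4H2O (5 equiv), THF/H2O (1:1), rt
Reagents that add atoms: sodium perborate tetrahydrate, O.O.O.O.[Na+].[O-]OB=O
Why: Perborate oxidation of an alkylboronate: the peroxide adds to boron, C3 shifts from boron to oxygen with retention to give borate 8, which hydrolyses to the tertiary alcohol, and the mild medium should spare the silylethyl ester and the acetal (the descriptor changes from R to S only because O outranks and B underranks the carbon substituents).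

Step 5
Reactants: 9 2-(trimethylsilyl)ethyl (3S)-3-hydroxy-5,5-dimethoxy-3-methylpentanoate
Product: 10 2-(trimethylsilyl)ethyl (3S)-3-hydroxy-3-methyl-5-oxopentanoate
Conditions: 1 M aq. HCl/THF (1:4), 0 °C to rt; pH 7 buffer work-up; crude aldehyde used at once
Reagents that add atoms: water, O
Why: Acid-catalysed hydrolysis of a dimethyl acetal through the oxocarbenium ion is fast for an unhindered aliphatic acetal under conditions that a silylethyl ester and a tertiary alcohol should tolerate, and the aldehyde level never exposes a free 5-hydroxyl that could lactonise.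

Step 6
Reactants: 10 2-(trimethylsilyl)ethyl (3S)-3-hydroxy-3-methyl-5-oxopentanoate
Product: 11 (3S)-3-hydroxy-3-methyl-5-oxo-5-[2-(trimethylsilyl)ethoxy]pentanoic acid
Conditions: NaClO2, NaH2PO4, 2-methyl-2-butene, t-BuOH/H2O, 0 °C to rt
Reagents that add atoms: sodium chlorite, [Na+].[O-]Cl=O
Why: Pinnick oxidation (chlorous acid adds to the aldehyde and fragments to the acid, the hypochlorous acid being trapped by the alkene) is the standard way to take a β-hydroxy aldehyde to the β-hydroxy acid at pH 3–4 without touching the ester or C3.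

Step 7
Reactants: 12 syringaldehyde
Product: 13 4-[(tert-butyldimethylsilyl)oxy]-3,5-dimethoxybenzaldehyde
Conditions: TBSCl (1.2 equiv), imidazole (2.5 equiv), DMF, rt
Reagents that add atoms: tert-butyldimethylsilyl chloride, CC(C)(C)[Si](C)(C)Cl
Why: Silylation of a phenol with the silyl chloride and imidazole is routine even between two ortho methoxy groups, and it removes the acidic OH before the base-mediated olefination.

Step 8
Reactants: 13 4-[(tert-butyldimethylsilyl)oxy]-3,5-dimethoxybenzaldehyde; 14 methyl 2-[bis(2,2,2-trifluoroethoxy)phosphoryl]acetate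
Product: 15 methyl (2Z)-3-{4-[(tert-butyldimethylsilyl)oxy]-3,5-dimethoxyphenyl}prop-2-enoate
Conditions: KN(SiMe3)2, 18-crown-6, THF, −78 °C
Reagents that add atoms: none
Why: Still–Gennari olefination: with the electron-poor trifluoroethyl phosphonate and a dissociated potassium counter-ion the first adduct eliminates faster than it equilibrates, so the kinetic Z-cinnamate should form from the aromatic aldehyde.

Step 9
Reactants: 15 methyl (2Z)-3-{4-[(tert-butyldimethylsilyl)oxy]-3,5-dimethoxyphenyl}prop-2-enoate
Product: 16 (2Z)-3-{4-[(tert-butyldimethylsilyl)oxy]-3,5-dimethoxyphenyl}prop-2-en-1-ol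
Conditions: iBu2AlH (2.5 equiv), CH2Cl2, −78 °C; aq. potassium sodium tartrate work-up
Reagents that add atoms: none
Why: 1,2-Reduction of a conjugated ester by iBu2AlH at low temperature should give the allylic alcohol without conjugate reduction or Z to E isomerisation, and the aryl silyl ether is inert to the hydride.

Step 10
Reactants: 11 (3S)-3-hydroxy-3-methyl-5-oxo-5-[2-(trimethylsilyl)ethoxy]pentanoic acid; 16 (2Z)-3-{4-[(tert-butyldimethylsilyl)oxy]-3,5-dimethoxyphenyl}prop-2-en-1-ol
Product: 17 1-[(2Z)-3-{4-[(tert-butyldimethylsilyl)oxy]-3,5-dimethoxyphenyl}prop-2-en-1-yl] 5-[2-(trimethylsilyl)ethyl] (3S)-3-hydroxy-3-methylpentanedioate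
Conditions: DCC (1.2 equiv), DMAP (0.2 equiv), CH2Cl2, 0 °C to rt, dark
Reagents that add atoms: none
Why: Steglich esterification: the acylpyridinium from 11 should be taken by the primary allylic alcohol far faster than by the hindered tertiary C3–OH, and the neutral medium does not ionise the electron-rich allylic C–O bond, so the Z geometry should be kept.

Step 11
Reactants: 17 1-[(2Z)-3-{4-[(tert-butyldimethylsilyl)oxy]-3,5-dimethoxyphenyl}prop-2-en-1-yl] 5-[2-(trimethylsilyl)ethyl] (3S)-3-hydroxy-3-methylpentanedioate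
Product: 19 (3R)-3-hydroxy-5-{[(2Z)-3-(4-hydroxy-3,5-dimethoxyphenyl)prop-2-en-1-yl]oxy}-3-methyl-5-oxopentanoic acid, via free-phenol silylethyl ester 18 (not isolated)
Conditions: Bu4NF (5 equiv), AcOH (3 equiv), THF, 0 °C to rt; pH 4 buffer work-up
Reagents that add atoms: none
Why: Fluoride-induced desilylation: the aryl silyl ether should fall first to give 18, then attack at the trimethylsilyl group triggers β-elimination of ethene and releases the C1 carboxylate, while the acetic acid buffer keeps the phenol protonated so that quinone-methide-type loss of the allylic carboxylate is held back (C3 is untouched; its descriptor becomes R because the sinapyl ester arm now outranks the free acid arm).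

**Compound list**

1 | diethylphosphonoacetic acid | CCOP(=O)(CC(=O)O)OCC | starting material
2 | 2-(trimethylsilyl)ethanol | C[Si](C)(C)CCO | starting material
3 | 2-(trimethylsilyl)ethyl 2-(diethoxyphosphoryl)acetate | CCOP(=O)(CC(=O)OCC[Si](C)(C)C)OCC | intermediate
4 | 4,4-dimethoxybutan-2-one | CC(=O)CC(OC)OC | starting material
5 | 2-(trimethylsilyl)ethyl (2E)-5,5-dimethoxy-3-methylpent-2-enoate | C[Si](C)(C)CCOC(=O)/C=C(\C)CC(OC)OC | intermediate
6 | bis(pinacolato)diboron | CC1(C)OB(OC1(C)C)B1OC(C)(C)C(C)(C)O1 | starting material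
7 | 2-(trimethylsilyl)ethyl (3R)-5,5-dimethoxy-3-methyl-3-(4,4,5,5-tetramethyl-1,3,2-dioxaborolan-2-yl)pentanoate | C[Si](C)(C)CCOC(=O)C[C@@](C)(B1OC(C)(C)C(C)(C)O1)CC(OC)OC | intermediate
8 | 2-(trimethylsilyl)ethyl (3S)-5,5-dimethoxy-3-methyl-3-[(4,4,5,5-tetramethyl-1,3,2-dioxaborolan-2-yl)oxy]pentanoate | C[Si](C)(C)CCOC(=O)C[C@@](C)(OB1OC(C)(C)C(C)(C)O1)CC(OC)OC | intermediate
9 | 2-(trimethylsilyl)ethyl (3S)-3-hydroxy-5,5-dimethoxy-3-methylpentanoate | C[Si](C)(C)CCOC(=O)C[C@@](C)(O)CC(OC)OC | intermediate
10 | 2-(trimethylsilyl)ethyl (3S)-3-hydroxy-3-methyl-5-oxopentanoate | C[Si](C)(C)CCOC(=O)C[C@@](C)(O)CC=O | intermediate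
11 | (3S)-3-hydroxy-3-methyl-5-oxo-5-[2-(trimethylsilyl)ethoxy]pentanoic acid | C[Si](C)(C)CCOC(=O)C[C@@](C)(O)CC(=O)O | intermediate
12 | syringaldehyde (4-hydroxy-3,5-dimethoxybenzaldehyde) | COc1cc(C=O)cc(OC)c1O | starting material
13 | 4-[(tert-butyldimethylsilyl)oxy]-3,5-dimethoxybenzaldehyde | COc1cc(C=O)cc(OC)c1O[Si](C)(C)C(C)(C)C | intermediate
14 | methyl 2-[bis(2,2,2-trifluoroethoxy)phosphoryl]acetate | COC(=O)CP(=O)(OCC(F)(F)F)OCC(F)(F)F | starting material
15 | methyl (2Z)-3-{4-[(tert-butyldimethylsilyl)oxy]-3,5-dimethoxyphenyl}prop-2-enoate | COC(=O)/C=C\c1cc(OC)c(O[Si](C)(C)C(C)(C)C)c(OC)c1 | intermediate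
16 | (2Z)-3-{4-[(tert-butyldimethylsilyl)oxy]-3,5-dimethoxyphenyl}prop-2-en-1-ol | OC/C=C\c1cc(OC)c(O[Si](C)(C)C(C)(C)C)c(OC)c1 | intermediate
17 | 1-[(2Z)-3-{4-[(tert-butyldimethylsilyl)oxy]-3,5-dimethoxyphenyl}prop-2-en-1-yl] 5-[2-(trimethylsilyl)ethyl] (3S)-3-hydroxy-3-methylpentanedioate | C[Si](C)(C)CCOC(=O)C[C@@](C)(O)CC(=O)OC/C=C\c1cc(OC)c(O[Si](C)(C)C(C)(C)C)c(OC)c1 | intermediate
18 | 1-[(2Z)-3-(4-hydroxy-3,5-dimethoxyphenyl)prop-2-en-1-yl] 5-[2-(trimethylsilyl)ethyl] (3S)-3-hydroxy-3-methylpentanedioate | C[Si](C)(C)CCOC(=O)C[C@@](C)(O)CC(=O)OC/C=C\c1cc(OC)c(O)c(OC)c1 | intermediate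
19 | (3R)-3-hydroxy-5-{[(2Z)-3-(4-hydroxy-3,5-dimethoxyphenyl)prop-2-en-1-yl]oxy}-3-methyl-5-oxopentanoic acid | COc1cc(/C=C\COC(=O)C[C@](C)(O)CC(=O)O)cc(OC)c1O | target

**Count and risks**

Total steps: 11. Longest linear sequence: 8 steps (steps 1 to 6, then 10 and 11); the sinapyl branch (steps 7 to 9) joins at step 10.

Step 3. The borylcupration of the trisubstituted enoate may be sluggish, or the ligand may discriminate poorly between two alkyl β-substituents, so that C3 is formed with insufficient enantiomeric purity. The fallback sets out from 5 and comes back at 9. iBu2AlH (CH2Cl2, −78 °C) reduces the ester of 5 to (2E)-5,5-dimethoxy-3-methylpent-2-en-1-ol F1. Sharpless asymmetric epoxidation (Ti(OiPr)4, L-(+)-diethyl tartrate, t-BuOOH, 4 Å molecular sieves, CH2Cl2, −20 °C) should give [(2S,3S)-3-(2,2-dimethoxyethyl)-3-methyloxiran-2-yl]methanol F2, the facial sense being that known for geraniol, which has the same substitution pattern. NaAlH2(OCH2CH2OMe)2 in THF delivers hydride to C2 and should give (3R)-5,5-dimethoxy-3-methylpentane-1,3-diol F3. TEMPO with catalytic NaOCl and stoichiometric NaClO2 at pH 6.7 oxidises only the primary alcohol to (3S)-3-hydroxy-5,5-dimethoxy-3-methylpentanoic acid F4, and DCC/DMAP esterification of F4 with 2 returns to 9.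

Step 5. Acid may dehydrate the tertiary β-hydroxy aldehyde to the enal, or the free β-hydroxy aldehyde may self-condense or close onto the C1 ester through its hydrate. The fallback sets out from 9 and comes back at 19; it avoids both aqueous acid and a free β-hydroxy aldehyde. Et3SiOTf/2,6-lutidine (CH2Cl2, −78 to 0 °C) silylates the tertiary alcohol to 2-(trimethylsilyl)ethyl (3S)-5,5-dimethoxy-3-methyl-3-[(triethylsilyl)oxy]pentanoate F5. A further portion of Et3SiOTf/2,6-lutidine followed by water cleaves the dimethyl acetal through a pyridinium adduct to 2-(trimethylsilyl)ethyl (3S)-3-methyl-5-oxo-3-[(triethylsilyl)oxy]pentanoate F6, a β-silyloxy aldehyde of the robust aldol-product type. Pinnick oxidation should give (3S)-3-methyl-5-oxo-3-[(triethylsilyl)oxy]-5-[2-(trimethylsilyl)ethoxy]pentanoic acid F7. DCC/DMAP coupling with 16 gives 1-[(2Z)-3-{4-[(tert-butyldimethylsilyl)oxy]-3,5-dimethoxyphenyl}prop-2-en-1-yl] 5-[2-(trimethylsilyl)ethyl] (3S)-3-methyl-3-[(triethylsilyl)oxy]pentanedioate F8, and Bu4NF/AcOH in THF removes all three silyl groups to give 19.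

Step 11. Once the phenol is free, a phenoxide may expel the allylic carboxylate (extended quinone methide), the Z-alkene may isomerise, or the silylethyl ester may cleave too slowly under the buffered conditions that protect against the first two. The fallback sets out from 11 and 13 and comes back at 19; it moves the desilylation to an alkyne stage and makes the Z-alkene last. Corey–Fuchs reaction of 13 (CBr4, PPh3, CH2Cl2, 0 °C) gives tert-butyl[4-(2,2-dibromoethenyl)-2,6-dimethoxyphenoxy]dimethylsilane F9. n-BuLi (2 equiv, THF, −78 °C) followed by paraformaldehyde gives 3-{4-[(tert-butyldimethylsilyl)oxy]-3,5-dimethoxyphenyl}prop-2-yn-1-ol F10. DCC/DMAP coupling with 11 gives 1-[3-{4-[(tert-butyldimethylsilyl)oxy]-3,5-dimethoxyphenyl}prop-2-yn-1-yl] 5-[2-(trimethylsilyl)ethyl] (3S)-3-hydroxy-3-methylpentanedioate F11. Bu4NF/AcOH then removes both silyl groups; at this stage a quinone methide would have to be a cumulene and no geometric isomer exists, so (3R)-3-hydroxy-5-{[3-(4-hydroxy-3,5-dimethoxyphenyl)prop-2-yn-1-yl]oxy}-3-methyl-5-oxopentanoic acid F12 should result. Lindlar semi-hydrogenation (H2, Pd/CaCO3 poisoned with Pb(OAc)2, quinoline, EtOAc, rt) then gives 19.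

**Further compounds**

F1 | step 3 | (2E)-5,5-dimethoxy-3-methylpent-2-en-1-ol | OC/C=C(\C)CC(OC)OC
F2 | step 3 | [(2S,3S)-3-(2,2-dimethoxyethyl)-3-methyloxiran-2-yl]methanol | OC[C@@H]1O[C@@]1(C)CC(OC)OC
F3 | step 3 | (3R)-5,5-dimethoxy-3-methylpentane-1,3-diol | OCC[C@@](C)(O)CC(OC)OC
F4 | step 3 | (3S)-3-hydroxy-5,5-dimethoxy-3-methylpentanoic acid | OC(=O)C[C@@](C)(O)CC(OC)OC
F5 | step 5 | 2-(trimethylsilyl)ethyl (3S)-5,5-dimethoxy-3-methyl-3-[(triethylsilyl)oxy]pentanoate | C[Si](C)(C)CCOC(=O)C[C@@](C)(O[Si](CC)(CC)CC)CC(OC)OC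
F6 | step 5 | 2-(trimethylsilyl)ethyl (3S)-3-methyl-5-oxo-3-[(triethylsilyl)oxy]pentanoate | C[Si](C)(C)CCOC(=O)C[C@@](C)(O[Si](CC)(CC)CC)CC=O
F7 | step 5 | (3S)-3-methyl-5-oxo-3-[(triethylsilyl)oxy]-5-[2-(trimethylsilyl)ethoxy]pentanoic acid | C[Si](C)(C)CCOC(=O)C[C@@](C)(O[Si](CC)(CC)CC)CC(=O)O
F8 | step 5 | 1-[(2Z)-3-{4-[(tert-butyldimethylsilyl)oxy]-3,5-dimethoxyphenyl}prop-2-en-1-yl] 5-[2-(trimethylsilyl)ethyl] (3S)-3-methyl-3-[(triethylsilyl)oxy]pentanedioate | C[Si](C)(C)CCOC(=O)C[C@@](C)(O[Si](CC)(CC)CC)CC(=O)OC/C=C\c1cc(OC)c(O[Si](C)(C)C(C)(C)C)c(OC)c1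
F9 | step 11 | tert-butyl[4-(2,2-dibromoethenyl)-2,6-dimethoxyphenoxy]dimethylsilane | BrC(Br)=Cc1cc(OC)c(O[Si](C)(C)C(C)(C)C)c(OC)c1
F10 | step 11 | 3-{4-[(tert-butyldimethylsilyl)oxy]-3,5-dimethoxyphenyl}prop-2-yn-1-ol | OCC#Cc1cc(OC)c(O[Si](C)(C)C(C)(C)C)c(OC)c1
F11 | step 11 | 1-[3-{4-[(tert-butyldimethylsilyl)oxy]-3,5-dimethoxyphenyl}prop-2-yn-1-yl] 5-[2-(trimethylsilyl)ethyl] (3S)-3-hydroxy-3-methylpentanedioate | C[Si](C)(C)CCOC(=O)C[C@@](C)(O)CC(=O)OCC#Cc1cc(OC)c(O[Si](C)(C)C(C)(C)C)c(OC)c1
F12 | step 11 | (3R)-3-hydroxy-5-{[3-(4-hydroxy-3,5-dimethoxyphenyl)prop-2-yn-1-yl]oxy}-3-methyl-5-oxopentanoic acid | OC(=O)C[C@@](C)(O)CC(=O)OCC#Cc1cc(OC)c(O)c(OC)c1
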